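**Retrosynthetic overview**
1. Ester C–O bond: Mitsunobu coupling of the primary side-chain alcohol with vanillic acid, last.
2. Oxygen bridge and C-7 carbinol: epoxidation of a hydroazulenol and transannular attack of its tertiary hydroxyl; side-chain CH2OH centre: hydroboration of an isopropenyl group.
3. Seven-membered ring: ring-closing metathesis, after adding a 3-methylbut-3-enyl Grignard reagent to a 2-allyl-2-methylcyclopentanone.
4. Quaternary carbon: anionic oxy-Cope [3,3] shift of the allyl adduct of a cyclopentenecarbaldehyde, then loss of the formyl carbon.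
5. Cyclopentene and first stereocentre: ozonolysis/aldol of (S)-limonene. Ring order: five-membered carbocycle, seven-membered carbocycle, oxygen-bridged rings.

Assumption: the target is read from its SMILES as having the side chain, the oxygen bridge and the angular methyl on one face of the cyclopentane; where an intermediate is a mixture at a centre or double bond that the next step removes, its SMILES leaves that element open.

**Route**

Step 1
Reactants: 1 (S)-(−)-limonene
Product: 3 (3S)-6-oxo-3-(prop-1-en-2-yl)heptanal, via secondary ozonide 2 (not isolated)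
Conditions: O3 (1.0 equiv), CH2Cl2, −78 °C; then Me2S, −78 °C to rt
Reagents that add atoms: ozone, [O-][O+]=O
Why: Ozonolysis (Criegee mechanism) with one equivalent of ozone cleaves the electron-rich trisubstituted ring alkene faster than the 1,1-disubstituted isopropenyl group, and the purchased C-4 stereocentre is not involved.

Step 2
Reactants: 3 (3S)-6-oxo-3-(prop-1-en-2-yl)heptanal
Product: 4 (5R)-2-methyl-5-(prop-1-en-2-yl)cyclopent-1-ene-1-carbaldehyde
Conditions: piperidine (20 mol %), AcOH (20 mol %), PhMe, 80 °C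
Reagents that add atoms: none
Why: Amine-catalysed intramolecular aldol condensation, in which the enamine of the aldehyde attacks the methyl ketone and water is lost, gives the cyclopentenecarbaldehyde, and the stereocentre, which is not alpha to either carbonyl, is kept.

Step 3
Reactants: 4 (5R)-2-methyl-5-(prop-1-en-2-yl)cyclopent-1-ene-1-carbaldehyde; 5 allylmagnesium bromide
Product: 6 (1RS)-1-[(5R)-2-methyl-5-(prop-1-en-2-yl)cyclopent-1-en-1-yl]but-3-en-1-ol
Conditions: Et2O, −78 °C to 0 °C; then H2O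
Reagents that add atoms: allylmagnesium bromide (5), C=CC[Mg]Br
Why: Grignard 1,2-addition to the enal, whose beta carbon is fully substituted, gives the 3-hydroxy-1,5-diene, and the new carbinol centre is a mixture that step 4 erases.

Step 4
Reactants: 6 (1RS)-1-[(5R)-2-methyl-5-(prop-1-en-2-yl)cyclopent-1-en-1-yl]but-3-en-1-ol
Product: 9 (1RS,2R,5S)-2-methyl-2-(prop-2-en-1-yl)-5-(prop-1-en-2-yl)cyclopentane-1-carbaldehyde, via potassium alkoxide 7 (not isolated), via potassium enolate 8 (not isolated)
Conditions: KH (1.3 equiv), 18-crown-6 (1.3 equiv), THF, 0 °C to rt; then H2O, −78 °C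
Reagents that add atoms: none
Why: Anionic oxy-Cope [3,3]-sigmatropic rearrangement, driven by formation of the enolate, passes through a chair on the ring face opposite the C-5 isopropenyl group and so forms the C-2 quaternary centre with the allyl group trans to isopropenyl (2R).

Step 5
Reactants: 9 (1RS,2R,5S)-2-methyl-2-(prop-2-en-1-yl)-5-(prop-1-en-2-yl)cyclopentane-1-carbaldehyde
Product: 10 (2R,5R)-2-methyl-2-(prop-2-en-1-yl)-5-(prop-1-en-2-yl)cyclopentan-1-one
Conditions: O2 (1 atm), Cu(OAc)2 (5 mol %), 2,2'-bipyridine (5 mol %), DABCO (1 equiv), DMF, 40 °C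
Reagents that add atoms: dioxygen, O=O
Why: Copper-catalysed aerobic oxidative deformylation (Van Rheenen-type, via the alpha-hydroperoxide and C–C cleavage to ketone plus formic acid) removes the formyl carbon, while C-2 is quaternary and the weak amine base does not enolise the product toward C-5, so both centres are kept.

Step 6
Reactants: 10 (2R,5R)-2-methyl-2-(prop-2-en-1-yl)-5-(prop-1-en-2-yl)cyclopentan-1-one; 11 4-bromo-2-methylbut-1-ene
Product: 13 (1S,2R,5R)-2-methyl-1-(3-methylbut-3-en-1-yl)-2-(prop-2-en-1-yl)-5-(prop-1-en-2-yl)cyclopentan-1-ol, via Grignard reagent 12 (not isolated)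
Conditions: 11, Mg, THF, rt; then 10, LaCl3·2LiCl (1 equiv), THF, 0 °C; then H2O
Reagents that add atoms: 4-bromo-2-methylbut-1-ene (11), CC(=C)CCBr
Why: Lanthanide-promoted Grignard 1,2-addition suppresses enolisation, and the nucleophile comes from the carbonyl face opposite the C-5 isopropenyl group, so the new tertiary hydroxyl (1S) is cis to isopropenyl and to the C-2 methyl and the two alkenyl arms are cis to each other.

Step 7
Reactants: 13 (1S,2R,5R)-2-methyl-1-(3-methylbut-3-en-1-yl)-2-(prop-2-en-1-yl)-5-(prop-1-en-2-yl)cyclopentan-1-ol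
Product: 14 (3R,3aS,8aR)-6,8a-dimethyl-3-(prop-1-en-2-yl)-2,3,4,5,8,8a-hexahydroazulen-3a(1H)-ol
Conditions: second-generation Grubbs catalyst (5 mol %), CH2Cl2 (0.005 M), 40 °C
Reagents that add atoms: none
Why: Ring-closing metathesis joins the allyl arm and the 1,1-disubstituted terminus of the cis-disposed butenyl arm to the trisubstituted cycloheptene with loss of ethene, and the hindered isopropenyl group on the other face cannot reach either partner.

Step 8
Reactants: 14 (3R,3aS,8aR)-6,8a-dimethyl-3-(prop-1-en-2-yl)-2,3,4,5,8,8a-hexahydroazulen-3a(1H)-ol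
Product: 16 (3R,3aS,8aR)-3-[(2S)-1-hydroxypropan-2-yl]-6,8a-dimethyl-2,3,4,5,8,8a-hexahydroazulen-3a(1H)-ol, via B-alkyl-9-BBN adduct 15 (not isolated)
Conditions: 9-BBN (2.5 equiv), THF, 0 °C to rt; then 3 M NaOH, 30% H2O2, 0 °C to rt
Reagents that add atoms: hydrogen peroxide, OO
Why: Brown hydroboration–oxidation with 9-BBN takes the 1,1-disubstituted alkene far faster than the trisubstituted ring alkene and, in the conformer with H-3 eclipsing the C=CH2 bond (A(1,3)-strain model), adds from the side away from the fully substituted C-3a, which sets the (2S) side-chain centre.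

Step 9
Reactants: 16 (3R,3aS,8aR)-3-[(2S)-1-hydroxypropan-2-yl]-6,8a-dimethyl-2,3,4,5,8,8a-hexahydroazulen-3a(1H)-ol
Product: 18 (3R,3aS,6S,7S,8aR)-3-[(2S)-1-hydroxypropan-2-yl]-6,8a-dimethyloctahydro-1H-3a,6-epoxyazulen-7-ol, via anti-epoxide 17 (not isolated)
Conditions: mCPBA (1.05 equiv), CH2Cl2, 0 °C; then CSA (10 mol %), rt
Reagents that add atoms: mCPBA, OOC(=O)c1cccc(Cl)c1
Why: Prilezhaev epoxidation of the only alkene on the face opposite the 3a-hydroxyl (as in the classical carotol-to-daucol oxidation) is followed by acid-catalysed transannular 5-exo opening at the tertiary C-6 with inversion, which fixes C-6 (S) and leaves the C-7 hydroxyl (S) trans to the new oxygen bridge.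

Step 10
Reactants: 18 (3R,3aS,6S,7S,8aR)-3-[(2S)-1-hydroxypropan-2-yl]-6,8a-dimethyloctahydro-1H-3a,6-epoxyazulen-7-ol; 19 vanillic acid
Product: 20 (2S)-2-[(3R,3aS,6S,7S,8aR)-7-hydroxy-6,8a-dimethyloctahydro-1H-3a,6-epoxyazulen-3-yl]propyl 4-hydroxy-3-methoxybenzoate
Conditions: PPh3 (1.3 equiv), DIAD (1.3 equiv), THF, 0 °C to rt
Reagents that add atoms: vanillic acid (19), COc1cc(C(=O)O)ccc1O
Why: Mitsunobu esterification activates only the unhindered primary alcohol (the C-7 secondary alcohol next to a quaternary carbon does not react) and the carboxylate is alkylated in preference to the less acidic phenol, so no protecting group is needed and no stereocentre changes.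

**Compound list**

1 | (S)-(−)-limonene, (4S)-1-methyl-4-(prop-1-en-2-yl)cyclohex-1-ene | CC1=CC[C@H](CC1)C(C)=C | starting material
2 | secondary ozonide, (4S)-1-methyl-4-(prop-1-en-2-yl)-7,8,9-trioxabicyclo[4.2.1]nonane, both bridgehead diastereomers, not isolated | CC12CC[C@@H](CC(OO1)O2)C(C)=C | intermediate
3 | (3S)-6-oxo-3-(prop-1-en-2-yl)heptanal | CC(=O)CC[C@@H](CC=O)C(C)=C | intermediate
4 | (5R)-2-methyl-5-(prop-1-en-2-yl)cyclopent-1-ene-1-carbaldehyde | CC1=C(C=O)[C@H](CC1)C(C)=C | intermediate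
5 | allylmagnesium bromide | C=CC[Mg]Br | starting material
6 | (1RS)-1-[(5R)-2-methyl-5-(prop-1-en-2-yl)cyclopent-1-en-1-yl]but-3-en-1-ol, both carbinol epimers | CC1=C(C(O)CC=C)[C@H](CC1)C(C)=C | intermediate
7 | potassium alkoxide, potassium (1RS)-1-[(5R)-2-methyl-5-(prop-1-en-2-yl)cyclopent-1-en-1-yl]but-3-en-1-olate, not isolated | CC1=C(C([O-])CC=C)[C@H](CC1)C(C)=C.[K+] | intermediate
8 | potassium enolate, potassium [(2R,5R)-2-methyl-2-(prop-2-en-1-yl)-5-(prop-1-en-2-yl)cyclopentylidene]methanolate, E/Z, not isolated | C=CC[C@@]1(C)CC[C@H](C(C)=C)C1=C[O-].[K+] | intermediate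
9 | (1RS,2R,5S)-2-methyl-2-(prop-2-en-1-yl)-5-(prop-1-en-2-yl)cyclopentane-1-carbaldehyde, allyl trans to isopropenyl, both C-1 epimers | C=CC[C@@]1(C)CC[C@H](C(C)=C)C1C=O | intermediate
10 | (2R,5R)-2-methyl-2-(prop-2-en-1-yl)-5-(prop-1-en-2-yl)cyclopentan-1-one | C=CC[C@@]1(C)CC[C@H](C(C)=C)C1=O | intermediate
11 | 4-bromo-2-methylbut-1-ene | CC(=C)CCBr | starting material
12 | Grignard reagent, (3-methylbut-3-en-1-yl)magnesium bromide, not isolated | CC(=C)CC[Mg]Br | intermediate
13 | (1S,2R,5R)-2-methyl-1-(3-methylbut-3-en-1-yl)-2-(prop-2-en-1-yl)-5-(prop-1-en-2-yl)cyclopentan-1-ol, OH, methyl and isopropenyl all cis | C=CC[C@@]1(C)CC[C@H](C(C)=C)[C@@]1(O)CCC(C)=C | intermediate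
14 | (3R,3aS,8aR)-6,8a-dimethyl-3-(prop-1-en-2-yl)-2,3,4,5,8,8a-hexahydroazulen-3a(1H)-ol | CC(=C)[C@H]1CC[C@]2(C)CC=C(C)CC[C@]12O | intermediate
15 | B-alkyl-9-BBN adduct, (3R,3aS,8aR)-3-[(2R)-1-(9-borabicyclo[3.3.1]nonan-9-yl)propan-2-yl]-6,8a-dimethyl-2,3,4,5,8,8a-hexahydroazulen-3a(1H)-ol, not isolated | C[C@H](CB1C2CCCC1CCC2)[C@H]1CC[C@]2(C)CC=C(C)CC[C@]12O | intermediate
16 | (3R,3aS,8aR)-3-[(2S)-1-hydroxypropan-2-yl]-6,8a-dimethyl-2,3,4,5,8,8a-hexahydroazulen-3a(1H)-ol | OC[C@@H](C)[C@H]1CC[C@]2(C)CC=C(C)CC[C@]12O | intermediate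
17 | anti-epoxide, (3R,3aS,6R,7S,8aR)-6,7-epoxy-3-[(2S)-1-hydroxypropan-2-yl]-6,8a-dimethyldecahydroazulen-3a-ol, oxirane on the face opposite the 3a-OH, not isolated | OC[C@@H](C)[C@H]1CC[C@]2(C)C[C@@H]3O[C@]3(C)CC[C@]12O | intermediate
18 | (3R,3aS,6S,7S,8aR)-3-[(2S)-1-hydroxypropan-2-yl]-6,8a-dimethyloctahydro-1H-3a,6-epoxyazulen-7-ol | OC[C@@H](C)[C@H]1CC[C@]2(C)C[C@H](O)[C@]3(C)CC[C@]12O3 | intermediate
19 | vanillic acid, 4-hydroxy-3-methoxybenzoic acid | COc1cc(C(=O)O)ccc1O | starting material
20 | (2S)-2-[(3R,3aS,6S,7S,8aR)-7-hydroxy-6,8a-dimethyloctahydro-1H-3a,6-epoxyazulen-3-yl]propyl 4-hydroxy-3-methoxybenzoate (CNP0277205.1) | COc1cc(C(=O)OC[C@@H](C)[C@H]2CC[C@]3(C)C[C@H](O)[C@]4(C)CC[C@]23O4)ccc1O | target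

**Step count and risks**

Total steps: 10. Longest linear sequence: 10 (the route is fully linear from 1).

Three steps most likely to fail:

Step 4 (anionic oxy-Cope). The new bond is made at a tetrasubstituted alkene carbon, so the alkoxide may fragment or show poor facial selectivity. The fallback sets out from 4 and comes back at 10 without a sigmatropic step. Condense 4 with morpholine (TsOH cat., PhMe, water removal) to its morpholine dienamine F1. Cleave the enamine double bond with O2/CuCl in MeCN to the cyclopentenone F2. Reduce F2 in 1,4 fashion with LiBH(s-Bu)3 at −78 °C to the regiodefined lithium enolate F3. Alkylate it in the same flask with allyl bromide, which enters trans to the isopropenyl group and gives 10.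

Step 8 (hydroboration). Acyclic facial control by one neighbouring ring carbon is the least certain stereochemical call of the route. The fallback sets out from 14 and comes back at 16, and it is stereoconvergent. Hydroborate 14 as before and carry the mixture of 16 and its side-chain epimer, the (2R)-diol F4, forward. TEMPO (cat.)/PhI(OAc)2 oxidises both 1,4-diols to the γ-lactones, the (2R)-lactone F5 and the (2S)-lactone F6. LiN(i-Pr)2 (THF, −78 °C) turns both into the single lithium enolate F7. 2,6-Di-tert-butylphenol protonates it at −78 °C from the open face next to H-3, which puts the methyl group on the side of C-2 and gives only the (2S)-lactone F6. LiAlH4 reduces F6 to 16.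

Step 9 (epoxidation and ring closure). If the peracid adds on the face of the 3a-hydroxyl, the epoxide cannot be opened from the back by that hydroxyl. The fallback sets out from 16 and comes back at 17, which closes to 18 as before. NBS in aqueous acetone gives the bromohydrin F8: the bromonium ion forms on the face the peracid prefers, and water opens it at the tertiary carbon from the other face. K2CO3 in MeOH closes F8 to the epoxide 17 on the face anti to the 3a-hydroxyl, and CSA then gives 18.

Further compounds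
F1 | step 4 | morpholine dienamine 4-{[(5R)-2-methyl-5-(prop-1-en-2-yl)cyclopent-2-en-1-ylidene]methyl}morpholine, E/Z | CC1=CC[C@H](C(C)=C)C1=CN1CCOCC1
F2 | step 4 | cyclopentenone (5R)-2-methyl-5-(prop-1-en-2-yl)cyclopent-2-en-1-one | CC1=CC[C@H](C(C)=C)C1=O
F3 | step 4 | lithium enolate, lithium (5R)-2-methyl-5-(prop-1-en-2-yl)cyclopent-1-en-1-olate | CC1=C([O-])[C@H](CC1)C(C)=C.[Li+]
F4 | step 8 | (2R)-diol (3R,3aS,8aR)-3-[(2R)-1-hydroxypropan-2-yl]-6,8a-dimethyl-2,3,4,5,8,8a-hexahydroazulen-3a(1H)-ol | OC[C@H](C)[C@H]1CC[C@]2(C)CC=C(C)CC[C@]12O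
F5 | step 8 | (2R)-lactone, γ-lactone of (2R)-2-[(3R,3aS,8aR)-3a-hydroxy-6,8a-dimethyl-1,2,3,3a,4,5,8,8a-octahydroazulen-3-yl]propanoic acid | C[C@H]1C(=O)O[C@@]23CCC(C)=CC[C@@]3(C)CC[C@H]12
F6 | step 8 | (2S)-lactone, γ-lactone of (2S)-2-[(3R,3aS,8aR)-3a-hydroxy-6,8a-dimethyl-1,2,3,3a,4,5,8,8a-octahydroazulen-3-yl]propanoic acid | C[C@@H]1C(=O)O[C@@]23CCC(C)=CC[C@@]3(C)CC[C@H]12
F7 | step 8 | lithium enolate of the lactones F5 and F6 | CC1=C([O-])O[C@@]23CCC(C)=CC[C@@]3(C)CC[C@H]12.[Li+]
F8 | step 9 | bromohydrin (3R,3aS,6R,7R,8aR)-7-bromo-3-[(2S)-1-hydroxypropan-2-yl]-6,8a-dimethyldecahydroazulene-3a,6-diol | OC[C@@H](C)[C@H]1CC[C@]2(C)C[C@@H](Br)[C@](C)(O)CC[C@]12O
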